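Ring A is disconnected into a squarate and a preformed ring C. The four contiguous oxygenated carbons C5–C8 are the four carbons of a mixed methyl tert-butyl squarate, and the ring-fusion bond C4a=C8a is the C5=C6 bond of a 2-aryl-4H-pyran-4-one carrying hydrogen at C6. One thermal operation opens the 4-pyranonyl-4-methoxycyclobutenone to a vinylketene and closes it onto pyranone C6, forming the C8–C8a bond and the whole flavone with O5, O6, O7 and O8 already differentiated (OMe, OMe, O-t-Bu, OH). The precursor is a cyclobutenone bearing tert-butoxy at C2, methoxy at C3, and methoxy plus the 6-aryl-4-oxopyran-3-yl group at C4.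

Key step: step 8

Remark: every stereocentre met on the way is racemic and is destroyed before the target, so none is controlled; di-tert-butyl squarate, used only in one fallback, is assumed to be purchasable.

Step 1
Reactants: 1 dimethyl squarate (3,4-dimethoxycyclobut-3-ene-1,2-dione)
Product: 3 methyl hydrogen squarate (3-hydroxy-4-methoxycyclobut-3-ene-1,2-dione), via sodium methyl squarate 2 (not isolated)
Conditions: NaOH (1.0 equiv), THF/H2O, 0 °C; then HCl (1.0 equiv), concentrate, extract into acetone, dry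
Reagents that add atoms: sodium hydroxide, [Na+].[OH-]
Why: Saponification of a vinylogous ester by addition–elimination of hydroxide should stop after one methoxy group, because the squarate monoanion 2 that results is no longer electrophilic.

Step 2
Reactants: 3 methyl hydrogen squarate
Product: 4 3-tert-butoxy-4-methoxycyclobut-3-ene-1,2-dione
Conditions: Cl3CC(=NH)O-t-Bu (2.5 equiv), CH2Cl2/cyclohexane, 0 °C to rt, acid 3 added slowly to the imidate; filter; chromatography on Et3N-deactivated silica
Reagents that add atoms: tert-butyl 2,2,2-trichloroacetimidate, CC(C)(C)OC(=N)C(Cl)(Cl)Cl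
Why: The strongly acidic vinylogous acid protonates the imidate, which then hands a tert-butyl cation to the squarate anion (imidate O-alkylation of an acid), a two-stage entry chosen because direct alkoxide exchange on 1 would scramble the ester groups, and alkylation at either conjugated oxygen leads to the same 1,2-dione.

Step 3
Reactants: 5 3,4-dimethoxybenzaldehyde; 6 (E)-1-methoxy-3-(trimethylsilyloxy)buta-1,3-diene
Product: 8 rac-2-(3,4-dimethoxyphenyl)-2,3-dihydro-4H-pyran-4-one, via silyl enol ether cycloadduct 7 (not isolated)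
Conditions: ZnCl2 (1.0 equiv), THF, rt; then TFA (cat.), CH2Cl2, 0 °C
Reagents that add atoms: none
Why: Lewis acid-promoted hetero-Diels–Alder reaction of the aldehyde with the electron-rich siloxydiene, followed by acid-induced loss of the silyl group and of methanol from 7, should give the vinylogous ester, whose C2 stereocentre forms as a racemate and is erased in step 5.

Step 4
Reactants: 8 rac-2-(3,4-dimethoxyphenyl)-2,3-dihydro-4H-pyran-4-one
Product: 9 rac-2-(3,4-dimethoxyphenyl)-5-iodo-2,3-dihydro-4H-pyran-4-one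
Conditions: I2 (1.5 equiv), pyridine/CH2Cl2 (1:1), 0 °C to rt; aq. Na2S2O3
Reagents that add atoms: iodine, II
Why: Pyridine-mediated α-iodination of an enone (conjugate addition, iodination, elimination) can only take place at C5, the single sp2 carbon next to the carbonyl group at this oxidation level, which is why the halogen is introduced before the ring is dehydrogenated; the racemic C2 centre is not touched.

Step 5
Reactants: 9 rac-2-(3,4-dimethoxyphenyl)-5-iodo-2,3-dihydro-4H-pyran-4-one
Product: 10 2-(3,4-dimethoxyphenyl)-5-iodo-4H-pyran-4-one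
Conditions: DDQ (2.0 equiv), 1,4-dioxane, 100 °C
Reagents that add atoms: none
Why: Quinone dehydrogenation by hydride abstraction from the benzylic, oxygen-bearing C2–H (stabilised by the dimethoxyphenyl group) and loss of a C3 proton should give the cross-conjugated pyranone and remove the only stereocentre, and a metal-free oxidant is chosen so that the vinyl iodide is not at risk.

Step 6
Reactants: 10 2-(3,4-dimethoxyphenyl)-5-iodo-4H-pyran-4-one; 4 3-tert-butoxy-4-methoxycyclobut-3-ene-1,2-dione
Product: 12 rac-2-tert-butoxy-4-hydroxy-3-methoxy-4-[6-(3,4-dimethoxyphenyl)-4-oxo-4H-pyran-3-yl]cyclobut-2-en-1-one, via pyranonylmagnesium chloride 11 (not isolated)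
Conditions: i-PrMgCl·LiCl (1.05 equiv), THF, −40 °C, 30 min; cannulate into 4 (1.2 equiv), THF, −78 °C; aq. NH4Cl; chromatography, regiochemistry to be checked by HMBC
Reagents that add atoms: none
Why: Iodine–magnesium exchange, as used on 3-iodochromones, should give an α-magnesiated vinylogous ester that adds 1,2 to the squarate (Grignard addition) at the carbonyl flanked by the methoxy carbon, since the other carbonyl is screened by the neighbouring tert-butoxy group and is the vinylogous ester of the better-donating methoxy group; the carbinol centre forms as a racemate and is lost in step 8.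

Step 7
Reactants: 12 rac-2-tert-butoxy-4-hydroxy-3-methoxy-4-[6-(3,4-dimethoxyphenyl)-4-oxo-4H-pyran-3-yl]cyclobut-2-en-1-one
Product: 13 rac-2-tert-butoxy-3,4-dimethoxy-4-[6-(3,4-dimethoxyphenyl)-4-oxo-4H-pyran-3-yl]cyclobut-2-en-1-one
Conditions: MeI (10 equiv), Ag2O (2 equiv), 4 Å MS, CH3CN, rt, dark
Reagents that add atoms: iodomethane, CI
Why: Silver oxide-assisted Williamson-type O-methylation should cap the hindered tertiary carbinol under nearly neutral conditions that avoid retro-addition of a free alkoxide and, unlike methyl triflate, do not alkylate the pyranone carbonyl oxygen; no stereocentre is formed.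

Step 8
Reactants: 13 rac-2-tert-butoxy-3,4-dimethoxy-4-[6-(3,4-dimethoxyphenyl)-4-oxo-4H-pyran-3-yl]cyclobut-2-en-1-one
Product: 16 7-tert-butoxy-8-hydroxy-5,6-dimethoxy-2-(3,4-dimethoxyphenyl)-4H-chromen-4-one, via dienylketene 14 (not isolated), via 8aH-chromene-4,8-dione 15 (not isolated)
Conditions: toluene (degassed, 0.01 M), 110 °C, Ar, base-washed glassware
Reagents that add atoms: none
Why: Heating cleaves the C1–C4 bond of the cyclobutenone by conrotatory 4π electrocyclic opening, and because the C4 methoxy donor rotates outward the pyranonyl group ends up cis to the ketene in 14. Thermal 6π electrocyclisation (disrotatory, six-membered carbocycle) then bonds the ketene carbon to pyranone C6, which becomes C8a, and the dienone 15 aromatises by moving the C8a hydrogen to the C8 oxygen, so ring A and the complete flavone arise in one operation. The closest known reaction type is the thermal ring expansion of 4-alkenyl- and 4-heteroaryl-4-alkoxycyclobutenones to alkoxyphenols, the pyranone C5=C6 bond serving here as the alkene partner. The only stereocentre formed, C8a of 15, is transient and racemic, and none remains in 16. The step needs inward rotation of the pyranonyl group, secured by the outward preference of the C4 methoxy group, and closure on carbon instead of on the pyranone carbonyl oxygen, secured because the latter would need a seven-membered ring. The oxygen pattern is fixed by the substrate (C4-OMe to 5-OMe, C3-OMe to 6-OMe, C2-O-t-Bu to 7-O-t-Bu, C1=O to 8-OH), and acid-free toluene at 110 °C should spare the tert-butyl ether.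

Step 9
Reactants: 16 7-tert-butoxy-8-hydroxy-5,6-dimethoxy-2-(3,4-dimethoxyphenyl)-4H-chromen-4-one
Product: 17 7-tert-butoxy-5,6,8-trimethoxy-2-(3,4-dimethoxyphenyl)-4H-chromen-4-one
Conditions: MeI (3 equiv), K2CO3 (2 equiv), acetone, 50 °C
Reagents that add atoms: iodomethane, CI
Why: Williamson O-methylation of the only free phenol, the 8-OH, under mild carbonate conditions should leave the tert-butyl ether and the pyranone untouched.

Step 10
Reactants: 17 7-tert-butoxy-5,6,8-trimethoxy-2-(3,4-dimethoxyphenyl)-4H-chromen-4-one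
Product: 18 7-hydroxy-5,6,8-trimethoxy-2-(3,4-dimethoxyphenyl)-4H-chromen-4-one (target)
Conditions: TFA/CH2Cl2 (1:4), 0 °C to rt
Reagents that add atoms: none
Why: Acidolysis of the aryl tert-butyl ether with loss of isobutene (E1-type cleavage) should free the 7-OH, whereas aryl methyl ethers, the peri 5-OMe included, are stable to trifluoroacetic acid at room temperature.

Compound list
1 | dimethyl squarate (3,4-dimethoxycyclobut-3-ene-1,2-dione) | COC1=C(OC)C(=O)C1=O | starting material
2 | sodium methyl squarate (sodium 2-methoxy-3,4-dioxocyclobut-1-en-1-olate) | COC1=C([O-])C(=O)C1=O.[Na+] | intermediate (not isolated)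
3 | methyl hydrogen squarate (3-hydroxy-4-methoxycyclobut-3-ene-1,2-dione) | COC1=C(O)C(=O)C1=O | intermediate
4 | 3-tert-butoxy-4-methoxycyclobut-3-ene-1,2-dione | COC1=C(OC(C)(C)C)C(=O)C1=O | intermediate
5 | 3,4-dimethoxybenzaldehyde | COc1ccc(C=O)cc1OC | starting material
6 | (E)-1-methoxy-3-(trimethylsilyloxy)buta-1,3-diene | CO/C=C/C(=C)O[Si](C)(C)C | starting material
7 | 2-(3,4-dimethoxyphenyl)-6-methoxy-4-(trimethylsilyloxy)-3,6-dihydro-2H-pyran (racemic, cis/trans mixture at C2/C6) | COc1ccc(C2CC(O[Si](C)(C)C)=CC(OC)O2)cc1OC | intermediate (not isolated)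
8 | rac-2-(3,4-dimethoxyphenyl)-2,3-dihydro-4H-pyran-4-one | COc1ccc(C2CC(=O)C=CO2)cc1OC | intermediate
9 | rac-2-(3,4-dimethoxyphenyl)-5-iodo-2,3-dihydro-4H-pyran-4-one | COc1ccc(C2CC(=O)C(I)=CO2)cc1OC | intermediate
10 | 2-(3,4-dimethoxyphenyl)-5-iodo-4H-pyran-4-one | COc1ccc(-c2cc(=O)c(I)co2)cc1OC | intermediate
11 | chloro[6-(3,4-dimethoxyphenyl)-4-oxo-4H-pyran-3-yl]magnesium (LiCl complex) | COc1ccc(-c2cc(=O)c([Mg]Cl)co2)cc1OC | intermediate (not isolated)
12 | rac-2-tert-butoxy-4-hydroxy-3-methoxy-4-[6-(3,4-dimethoxyphenyl)-4-oxo-4H-pyran-3-yl]cyclobut-2-en-1-one | COC1=C(OC(C)(C)C)C(=O)C1(O)c1coc(-c2ccc(OC)c(OC)c2)cc1=O | intermediate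
13 | rac-2-tert-butoxy-3,4-dimethoxy-4-[6-(3,4-dimethoxyphenyl)-4-oxo-4H-pyran-3-yl]cyclobut-2-en-1-one | COC1=C(OC(C)(C)C)C(=O)C1(OC)c1coc(-c2ccc(OC)c(OC)c2)cc1=O | intermediate
14 | (3Z)-2-tert-butoxy-3,4-dimethoxy-4-[6-(3,4-dimethoxyphenyl)-4-oxo-4H-pyran-3-yl]buta-1,3-dien-1-one (pyranonyl group cis to the ketene carbon) | O=C=C(OC(C)(C)C)/C(OC)=C(/OC)c1coc(-c2ccc(OC)c(OC)c2)cc1=O | intermediate (not isolated)
15 | rac-7-tert-butoxy-2-(3,4-dimethoxyphenyl)-5,6-dimethoxy-8aH-chromene-4,8-dione | COC1=C(OC(C)(C)C)C(=O)C2OC(c3ccc(OC)c(OC)c3)=CC(=O)C2=C1OC | intermediate (not isolated)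
16 | 7-tert-butoxy-8-hydroxy-5,6-dimethoxy-2-(3,4-dimethoxyphenyl)-4H-chromen-4-one | COc1ccc(-c2cc(=O)c3c(OC)c(OC)c(OC(C)(C)C)c(O)c3o2)cc1OC | intermediate
17 | 7-tert-butoxy-5,6,8-trimethoxy-2-(3,4-dimethoxyphenyl)-4H-chromen-4-one | COc1ccc(-c2cc(=O)c3c(OC)c(OC)c(OC(C)(C)C)c(OC)c3o2)cc1OC | intermediate
18 | 7-hydroxy-5,6,8-trimethoxy-2-(3,4-dimethoxyphenyl)-4H-chromen-4-one | COc1ccc(-c2cc(=O)c3c(OC)c(OC)c(O)c(OC)c3o2)cc1OC | target

Total step count: 10 (steps 1–2 for the squarate arm, steps 3–5 for the pyranone arm, steps 6–10 after the two arms meet).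
Longest linear sequence: 8 steps (5 to 18 through steps 3–10).

Steps most likely to fail

Step 6. The two squarate carbonyls may not be discriminated well enough, or the wrong one may be attacked, so that the 6-O/7-O pattern would be carried through the ring expansion reversed or as a mixture. The fallback sets out from 10 and makes the regiochemistry irrelevant by using a symmetric squarate. Grignard reagent 11, made from 10 as in step 6, would be added to purchased di-tert-butyl squarate (CC(C)(C)OC1=C(OC(C)(C)C)C(=O)C1=O) to give the racemic di-tert-butoxy carbinol F1. MeI/Ag2O would give its methyl ether F2, and heating in toluene the 6,7-di-tert-butoxy-8-hydroxy-5-methoxyflavone F3. MeI/K2CO3 would give the 5,8-dimethyl ether F4, and TFA in CH2Cl2 would remove both tert-butyl groups to give the 6,7-diol F5. BnBr (1.0 equiv) with K2CO3 in DMF at room temperature should benzylate the more acidic 7-OH, which lies para to the pyranone carbonyl, to give the 7-benzyl ether F6. MeI/K2CO3 would then give the 6-methyl ether F7, and hydrogenolysis (H2, 10% Pd/C, EtOAc) comes back to the route at 18.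

Step 8. The 6π closure onto the cross-conjugated C5=C6 bond of ring C may be slow, so that the ketene oligomerises or, at the higher temperature then needed, the tert-butyl ether is lost as isobutene. The fallback sets out from 9 and moves the ring expansion onto a plain dihydropyran enol ether, the alkenyl partner for which this rearrangement is best established, restoring ring C afterwards.
- NaBH4/CeCl3·7H2O in MeOH at −40 °C (1,2-reduction) would give the allylic alcohol F8, mainly 2,4-cis, which is used as the mixture.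
- TBSCl/imidazole in DMF would give the silyl ether F9.
- t-BuLi (2.1 equiv) in THF at −78 °C would give the vinyllithium F10, which is added to 4 at −78 °C to give the carbinol F11 (same regiochemical check as in step 6).
- MeI/Ag2O would give the methyl ether F12, and toluene at 110 °C the chroman-8-ol F13.
- MeI/K2CO3 would give the 8-methyl ether F14, and Bu4NF in THF the flavan-4-ol F15.
- MnO2 in CH2Cl2 would give the flavanone F16, and DDQ in dioxane at 100 °C comes back to the route at 17.

Step 5. Hydride abstraction from the iodinated vinylogous ester may be slow, so that DDQ attacks the electron-rich aryl ring or iodine is lost on long heating. The fallback sets out from 9 and replaces direct dehydrogenation by selenation and oxidative elimination. Kinetic deprotonation at C3 with LiN(SiMe3)2 in THF at −78 °C would give the lithium dienolate F17, and PhSeCl at −78 °C the α-phenylselanyl ketone F18, with selenium expected trans to the aryl group. H2O2/pyridine in CH2Cl2 at 0 °C to room temperature would give the selenoxide F19, whose syn-elimination with the C2 hydrogen comes back to the route at 10.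

Further compounds
F1 | step 6 | rac-2,3-di-tert-butoxy-4-hydroxy-4-[6-(3,4-dimethoxyphenyl)-4-oxo-4H-pyran-3-yl]cyclobut-2-en-1-one | CC(C)(C)OC1=C(OC(C)(C)C)C(=O)C1(O)c1coc(-c2ccc(OC)c(OC)c2)cc1=O
F2 | step 6 | rac-2,3-di-tert-butoxy-4-methoxy-4-[6-(3,4-dimethoxyphenyl)-4-oxo-4H-pyran-3-yl]cyclobut-2-en-1-one | CC(C)(C)OC1=C(OC(C)(C)C)C(=O)C1(OC)c1coc(-c2ccc(OC)c(OC)c2)cc1=O
F3 | step 6 | 6,7-di-tert-butoxy-8-hydroxy-5-methoxy-2-(3,4-dimethoxyphenyl)-4H-chromen-4-one | COc1ccc(-c2cc(=O)c3c(OC)c(OC(C)(C)C)c(OC(C)(C)C)c(O)c3o2)cc1OC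
F4 | step 6 | 6,7-di-tert-butoxy-5,8-dimethoxy-2-(3,4-dimethoxyphenyl)-4H-chromen-4-one | COc1ccc(-c2cc(=O)c3c(OC)c(OC(C)(C)C)c(OC(C)(C)C)c(OC)c3o2)cc1OC
F5 | step 6 | 6,7-dihydroxy-5,8-dimethoxy-2-(3,4-dimethoxyphenyl)-4H-chromen-4-one | COc1ccc(-c2cc(=O)c3c(OC)c(O)c(O)c(OC)c3o2)cc1OC
F6 | step 6 | 7-benzyloxy-6-hydroxy-5,8-dimethoxy-2-(3,4-dimethoxyphenyl)-4H-chromen-4-one | COc1ccc(-c2cc(=O)c3c(OC)c(O)c(OCc4ccccc4)c(OC)c3o2)cc1OC
F7 | step 6 | 7-benzyloxy-5,6,8-trimethoxy-2-(3,4-dimethoxyphenyl)-4H-chromen-4-one | COc1ccc(-c2cc(=O)c3c(OC)c(OC)c(OCc4ccccc4)c(OC)c3o2)cc1OC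
F8 | step 8 | 2-(3,4-dimethoxyphenyl)-5-iodo-3,4-dihydro-2H-pyran-4-ol (racemic, mainly 2,4-cis, used as the mixture) | COc1ccc(C2CC(O)C(I)=CO2)cc1OC
F9 | step 8 | 4-(tert-butyldimethylsilyloxy)-2-(3,4-dimethoxyphenyl)-5-iodo-3,4-dihydro-2H-pyran (racemic, diastereomer mixture) | COc1ccc(C2CC(O[Si](C)(C)C(C)(C)C)C(I)=CO2)cc1OC
F10 | step 8 | [4-(tert-butyldimethylsilyloxy)-2-(3,4-dimethoxyphenyl)-3,4-dihydro-2H-pyran-5-yl]lithium (racemic, diastereomer mixture) | COc1ccc(C2CC(O[Si](C)(C)C(C)(C)C)C([Li])=CO2)cc1OC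
F11 | step 8 | 2-tert-butoxy-4-[4-(tert-butyldimethylsilyloxy)-2-(3,4-dimethoxyphenyl)-3,4-dihydro-2H-pyran-5-yl]-4-hydroxy-3-methoxycyclobut-2-en-1-one (racemic, diastereomer mixture) | COC1=C(OC(C)(C)C)C(=O)C1(O)C1=COC(c2ccc(OC)c(OC)c2)CC1O[Si](C)(C)C(C)(C)C
F12 | step 8 | 2-tert-butoxy-4-[4-(tert-butyldimethylsilyloxy)-2-(3,4-dimethoxyphenyl)-3,4-dihydro-2H-pyran-5-yl]-3,4-dimethoxycyclobut-2-en-1-one (racemic, diastereomer mixture) | COC1=C(OC(C)(C)C)C(=O)C1(OC)C1=COC(c2ccc(OC)c(OC)c2)CC1O[Si](C)(C)C(C)(C)C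
F13 | step 8 | 7-tert-butoxy-4-(tert-butyldimethylsilyloxy)-2-(3,4-dimethoxyphenyl)-5,6-dimethoxychroman-8-ol (racemic, diastereomer mixture) | COc1ccc(C2CC(O[Si](C)(C)C(C)(C)C)c3c(OC)c(OC)c(OC(C)(C)C)c(O)c3O2)cc1OC
F14 | step 8 | 7-tert-butoxy-4-(tert-butyldimethylsilyloxy)-2-(3,4-dimethoxyphenyl)-5,6,8-trimethoxychroman (racemic, diastereomer mixture) | COc1ccc(C2CC(O[Si](C)(C)C(C)(C)C)c3c(OC)c(OC)c(OC(C)(C)C)c(OC)c3O2)cc1OC
F15 | step 8 | 7-tert-butoxy-2-(3,4-dimethoxyphenyl)-5,6,8-trimethoxychroman-4-ol (racemic, diastereomer mixture) | COc1ccc(C2CC(O)c3c(OC)c(OC)c(OC(C)(C)C)c(OC)c3O2)cc1OC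
F16 | step 8 | rac-7-tert-butoxy-2-(3,4-dimethoxyphenyl)-5,6,8-trimethoxychroman-4-one | COc1ccc(C2CC(=O)c3c(OC)c(OC)c(OC(C)(C)C)c(OC)c3O2)cc1OC
F17 | step 5 | lithium 2-(3,4-dimethoxyphenyl)-5-iodo-2H-pyran-4-olate (racemic) | COc1ccc(C2C=C(O[Li])C(I)=CO2)cc1OC
F18 | step 5 | 2-(3,4-dimethoxyphenyl)-5-iodo-3-(phenylselanyl)-2,3-dihydro-4H-pyran-4-one (racemic, 2,3-trans expected) | COc1ccc(C2OC=C(I)C(=O)C2[Se]c2ccccc2)cc1OC
F19 | step 5 | 2-(3,4-dimethoxyphenyl)-5-iodo-3-(phenylseleninyl)-2,3-dihydro-4H-pyran-4-one (racemic, diastereomer mixture) | COc1ccc(C2OC=C(I)C(=O)C2[Se](=O)c2ccccc2)cc1OC
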